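Everything rests on opening the ten-membered carbocycle at C1–C2. The feature used is the cis C2=C3 double bond of that ring, flanked by the epoxide carbons C1 and C4: a C2≡C3 triple bond can stand in for it, and the C1 oxygen then arrives as a propargylic hydroxyl that is later closed onto C10. One chromium/nickel alkynyl–aldehyde coupling forms C1–C2, closes the ring as a cyclodecyne and sets C1. Its substrate is an open-chain butenolide carrying the 4,5-epoxide and a C2 iodoalkyne on one arm and, on the other, the C8 methacrylate and the tertiary C10 carbinol flanked by the C1 aldehyde and a silyl-protected C14 hydroxymethyl group.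

Key step: step 17

Remark: atoms carry germacranolide numbers (ring C1–C10, lactone carbonyl C12 on C11, acetoxymethyl C13, hydroxymethyl C14 on C10, methyl C15 on C4); C14 is protected as its tert-butyldiphenylsilyl (TBDPS) ether so that the triethylsilyl (TES) ether masking the C10 hydroxyl up to the step before cyclisation can be removed selectively (PMB = 4-methoxybenzyl).

Step 1
Reactants: 1 prop-2-yn-1-ol; 2 allylmagnesium bromide
Product: 3 2-methylidenepent-4-en-1-ol
Conditions: 2 (3 equiv), CuI (10 mol%), Et2O, −10 °C → rt; then H2O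
Reagents that add atoms: none
Why: Copper-catalysed, hydroxyl-directed carbomagnesiation of the propargylic alcohol places the allyl group on the internal alkyne carbon, and protonolysis of the vinylmagnesium intermediate gives the 2-substituted allylic alcohol.

Step 2
Reactants: 3 2-methylidenepent-4-en-1-ol
Product: 4 [(2S)-2-(prop-2-en-1-yl)oxiran-2-yl]methanol
Conditions: Ti(OiPr)4 (10 mol%), L-(+)-DIPT (12 mol%), t-BuOOH, 4 Å MS, CH2Cl2, −20 °C
Reagents that add atoms: tert-butyl hydroperoxide, `CC(C)(C)OO`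
Why: Sharpless asymmetric epoxidation touches only the allylic-alcohol alkene, and with L-(+)-tartrate the oxygen should be delivered to the face that gives the (S)-epoxide, which fixes C10.

Step 3
Reactants: 4 [(2S)-2-(prop-2-en-1-yl)oxiran-2-yl]methanol
Product: 5 (2S)-2-[(4-methoxybenzyloxy)methyl]pent-4-ene-1,2-diol
Conditions: 4-methoxybenzyl alcohol (5 equiv), NaH (0.2 equiv), DMF, 60 °C
Reagents that add atoms: 4-methoxybenzyl alcohol, `COc1ccc(CO)cc1`
Why: Base-catalysed SN2 opening of the 2,2-disubstituted epoxide by the benzylic alkoxide at its CH2 terminus leaves the C10–O bond intact, so C10 keeps its configuration (a Payne shift of the epoxy alkoxide is degenerate and leads to the same enantiomer).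

Step 4
Reactants: 5 (2S)-2-[(4-methoxybenzyloxy)methyl]pent-4-ene-1,2-diol
Product: 7 (4R)-4-[(TBDPS-oxy)methyl]-5-(PMB-oxy)-4-(TES-oxy)pent-1-ene, via mono-silyl ether 6 (not isolated)
Conditions: TBDPSCl, imidazole, CH2Cl2, 0 °C; then TESOTf, 2,6-lutidine, −78 → 0 °C
Reagents that add atoms: tert-butyl(chloro)diphenylsilane, `CC(C)(C)[Si](Cl)(c1ccccc1)c1ccccc1`; triethylsilyl trifluoromethanesulfonate, `CC[Si](CC)(CC)OS(=O)(=O)C(F)(F)F`
Why: Silyl ether formation in two stages: the bulky chloride silylates only the primary hydroxyl (C14) and the silyl triflate then caps the hindered tertiary C10 hydroxyl.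

Step 5
Reactants: 7 (4R)-4-[(TBDPS-oxy)methyl]-5-(PMB-oxy)-4-(TES-oxy)pent-1-ene
Product: 9 (3R)-3-[(TBDPS-oxy)methyl]-4-(PMB-oxy)-3-(TES-oxy)butanal, via ozonide 8 (not isolated)
Conditions: O3, CH2Cl2, −78 °C (stopped at first blue colour); then PPh3, −78 °C → rt
Reagents that add atoms: ozone, `[O-][O+]=O`
Why: Ozonolysis with reductive work-up cleaves the only C=C bond to the C8 aldehyde, the terminal alkene reacting far faster than the anisyl ring.

Step 6
Reactants: 9 (3R)-3-[(TBDPS-oxy)methyl]-4-(PMB-oxy)-3-(TES-oxy)butanal; 10 methyl propiolate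
Product: 11 methyl (4S,6R)-4-hydroxy-6-[(TBDPS-oxy)methyl]-7-(PMB-oxy)-6-(TES-oxy)hept-2-ynoate
Conditions: Me2Zn, ProPhenol ligand (enantiomer chosen for Re-face addition), Ph3PO (cat.), toluene, 4 °C
Reagents that add atoms: none
Why: Zinc–ProPhenol catalysed asymmetric alkynylation: the alkynylzinc reagent from methyl propiolate adds to the Re face of the aldehyde under catalyst control and sets C8 as S.

Step 7
Reactants: 11 methyl (4S,6R)-4-hydroxy-6-[(TBDPS-oxy)methyl]-7-(PMB-oxy)-6-(TES-oxy)hept-2-ynoate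
Product: 12 methyl (4S,6R)-4-(methacryloyloxy)-6-[(TBDPS-oxy)methyl]-7-(PMB-oxy)-6-(TES-oxy)hept-2-ynoate
Conditions: methacrylic anhydride, i-Pr2NEt, DMAP (cat.), CH2Cl2, −20 °C
Reagents that add atoms: methacrylic anhydride, `C=C(C)C(=O)OC(=O)C(C)=C`
Why: DMAP-catalysed acylation of the secondary propargylic alcohol, run cold so that esterification outpaces base-induced isomerisation of the hydroxy ynoate; the ester also serves as the C8 protecting group.

Step 8
Reactants: 12 methyl (4S,6R)-4-(methacryloyloxy)-6-[(TBDPS-oxy)methyl]-7-(PMB-oxy)-6-(TES-oxy)hept-2-ynoate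
Product: 13 methyl (2Z,4S,6R)-2-(hydroxymethyl)-3-iodo-4-(methacryloyloxy)-6-[(TBDPS-oxy)methyl]-7-(PMB-oxy)-6-(TES-oxy)hept-2-enoate
Conditions: MgI2, monomeric CH2O (from cracked paraformaldehyde), CH2Cl2, 0 °C
Reagents that add atoms: formaldehyde, `C=O`; magnesium iodide, `[Mg+2].[I-].[I-]`
Why: Iodide-triggered aldol (β-iodo Morita–Baylis–Hillman reaction): iodide adds to C7 of the magnesium-activated ynoate and the allenolate takes up formaldehyde at C11, which, as with propiolates under these conditions, is expected to give the isomer with iodine cis to the ester.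

Step 9
Reactants: 13 methyl (2Z,4S,6R)-2-(hydroxymethyl)-3-iodo-4-(methacryloyloxy)-6-[(TBDPS-oxy)methyl]-7-(PMB-oxy)-6-(TES-oxy)hept-2-enoate
Product: 14 methyl (2Z,4S,6R)-2-(acetoxymethyl)-3-iodo-4-(methacryloyloxy)-6-[(TBDPS-oxy)methyl]-7-(PMB-oxy)-6-(TES-oxy)hept-2-enoate
Conditions: Ac2O, pyridine, DMAP (cat.), CH2Cl2, 0 °C
Reagents that add atoms: acetic anhydride, `CC(=O)OC(C)=O`
Why: Acetylation of the only free (primary allylic) hydroxyl installs the C13 acetate and stops acyl migration from C8.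

Step 10
Reactants: 15 (Z)-3-methylpent-2-en-4-yn-1-ol
Product: 16 [(2S,3R)-3-ethynyl-3-methyloxiran-2-yl]methanol
Conditions: Ti(OiPr)4 (10 mol%), L-(+)-DIPT (12 mol%), t-BuOOH, 4 Å MS, CH2Cl2, −20 °C
Reagents that add atoms: tert-butyl hydroperoxide, `CC(C)(C)OO`
Why: Sharpless asymmetric epoxidation of the trisubstituted Z-allylic alcohol; L-(+)-tartrate should deliver oxygen to the face that sets C4 as R and C5 as S, and the Z-alkene fixes the alkyne cis to the carbinol carbon.

Step 11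
Reactants: 16 [(2S,3R)-3-ethynyl-3-methyloxiran-2-yl]methanol
Product: 17 (2R,3R)-3-ethynyl-3-methyloxirane-2-carbaldehyde
Conditions: Dess–Martin periodinane, pyridine, CH2Cl2, 0 °C
Reagents that add atoms: none
Why: Dess–Martin oxidation under buffered, non-epimerising conditions gives the epoxy aldehyde, which is used without storage.

Step 12
Reactants: 14 methyl (2Z,4S,6R)-2-(acetoxymethyl)-3-iodo-4-(methacryloyloxy)-6-[(TBDPS-oxy)methyl]-7-(PMB-oxy)-6-(TES-oxy)hept-2-enoate; 17 (2R,3R)-3-ethynyl-3-methyloxirane-2-carbaldehyde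
Product: 19 open-chain alkyne butenolide (4R,5S,6S,8S,10R; 1-OPMB; 10-OTES; 14-OTBDPS), via hydroxy ester 18 (not isolated)
Conditions: CrCl2 (4 equiv), NiCl2 (2 mol%), DMSO, rt
Reagents that add atoms: none
Why: Nozaki–Hiyama–Kishi coupling followed by lactonisation: the alkenylchromium species formed at C7 adds to the epoxy aldehyde anti to the epoxide C–O bond (Felkin–Anh control), setting C6 as S, and the chromium alkoxide closes onto the cis methyl ester to give the butenolide.

Step 13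
Reactants: 19 open-chain alkyne butenolide (1-OPMB; 10-OTES; 14-OTBDPS)
Product: 20 C1 alcohol of the alkyne butenolide (10-OTES; 14-OTBDPS)
Conditions: DDQ, CH2Cl2/pH 7 buffer, 0 °C
Reagents that add atoms: none
Why: Oxidative cleavage of the p-methoxybenzyl ether (hydride abstraction, hydrolysis of the oxocarbenium ion); the neighbouring C10 oxygen is silylated, so no benzylidene acetal can form.

Step 14
Reactants: 20 C1 alcohol of the alkyne butenolide
Product: 21 C2 iodoalkyne C1 alcohol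
Conditions: N-iodosuccinimide, AgNO3 (10 mol%), acetone, rt, dark
Reagents that add atoms: N-iodosuccinimide, `O=C1CCC(=O)N1I`
Why: Silver-catalysed electrophilic iodination of the terminal alkyne through its silver acetylide; no base is needed.

Step 15
Reactants: 21 C2 iodoalkyne C1 alcohol
Product: 22 C2 iodoalkyne C1 aldehyde (10-OTES; 14-OTBDPS)
Conditions: Dess–Martin periodinane, pyridine, CH2Cl2, 0 °C
Reagents that add atoms: none
Why: Dess–Martin oxidation of the only free (primary) hydroxyl to the α-silyloxy aldehyde.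

Step 16
Reactants: 22 C2 iodoalkyne C1 aldehyde (10-OTES; 14-OTBDPS)
Product: 23 iodoalkynyl epoxide butenolide with C1 aldehyde and free C10 hydroxyl (4R,5S,6S,8S,10S; 14-OTBDPS)
Conditions: HF·pyridine, pyridine, THF, 0 °C
Reagents that add atoms: none
Why: Buffered fluoride desilylation removes the triethylsilyl ether selectively over the primary tert-butyldiphenylsilyl ether and frees the chelating C10 hydroxyl only now, so the α-hydroxy aldehyde is used at once.

Step 17
Reactants: 23 iodoalkynyl epoxide butenolide with C1 aldehyde and free C10 hydroxyl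
Product: 24 cyclodecyne 1,10-diol (1S,4R,5S,6S,8S,10S; 14-OTBDPS)
Conditions: CrCl2 (10 equiv), NiCl2 (10 mol%), THF, rt, slow addition to 1 mM
Reagents that add atoms: none
Why: Nozaki–Hiyama–Kishi alkynylation: CrCl2 reduces NiCl2 to zerovalent nickel, which undergoes oxidative addition to the C2–I bond; the alkynyl group is passed on to trivalent chromium and this alkynylchromium species attacks the C1 aldehyde. The closest known reaction type is the CrCl2/NiCl2 cyclisation of ω-iodoalkynyl aldehydes to nine- and ten-membered cycloalkynols. The ten-membered ring closes in a 10-exo-trig mode (C2 onto the carbonyl carbon C1, carbonyl oxygen outside the ring), the six-atom chain C5–C10, already bent by the cis-epoxide and the butenolide, spanning the four collinear atoms C1–C4. The new stereocentre C1 is controlled by a five-membered chromium chelate between the aldehyde oxygen and the free C10 hydroxyl, which holds the carbonyl syn to the C10–O bond so that the ring-bound alkynyl carbon adds from the C9 side, away from the C14 silyloxymethyl arm, to give the 1S carbinol. The step needs that C1 epimer (the one that closes to the epoxide with inversion) and ring closure in preference to intermolecular coupling, which the chelating hydroxyl and slow addition to high dilution are meant to secure. Neither base nor acid is present, so the butenolide, both esters, the alkynyl epoxide and the silyl ether should survive.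

Step 18
Reactants: 24 cyclodecyne 1,10-diol
Product: 25 (2Z)-cyclodecene 1,10-diol (1S,4R,5S,6S,8S,10S; 14-OTBDPS)
Conditions: H2 (1 atm), Pd/CaCO3 poisoned with Pb(OAc)2, quinoline, EtOAc, rt
Reagents that add atoms: none
Why: Syn semihydrogenation on lead-poisoned palladium stops at the alkene and, within the ring, can only give the cis C2=C3 bond; the conjugated methacrylate and tetrasubstituted butenolide alkenes react much more slowly.

Step 19
Reactants: 25 (2Z)-cyclodecene 1,10-diol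
Product: 26 14-O-TBDPS ether of the target (1R,4R,5S,6S,8S,10S)
Conditions: PPh3, DIAD, toluene, 0 °C → rt
Reagents that add atoms: none
Why: Mitsunobu cyclodehydration: the secondary allylic C1 hydroxyl is activated as its oxyphosphonium ion and displaced by the adjacent tertiary C10 hydroxyl in a 3-exo-tet SN2 closure, which inverts C1 to R and leaves C10 unchanged.

Step 20
Reactants: 26 14-O-TBDPS ether of the target
Product: 27 CNP0207684.1 (target)
Conditions: TBAF, AcOH (1:1), THF, 0 °C → rt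
Reagents that add atoms: none
Why: Acetic acid-buffered fluoride desilylation frees the C14 hydroxyl without exposing the butenolide, the esters or the two epoxides to base.

Compound list
1 | prop-2-yn-1-ol | `C#CCO` | starting material
2 | allylmagnesium bromide | `C=CC[Mg]Br` | starting material
3 | 2-methylidenepent-4-en-1-ol | `C=CCC(=C)CO` | intermediate
4 | [(2S)-2-(prop-2-en-1-yl)oxiran-2-yl]methanol | `C=CC[C@]1(CO)CO1` | intermediate
5 | (2S)-2-[(4-methoxybenzyloxy)methyl]pent-4-ene-1,2-diol | `C=CC[C@@](CO)(O)COCc1ccc(OC)cc1` | intermediate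
6 | (2R)-1-(tert-butyldiphenylsilyloxy)-2-[(4-methoxybenzyloxy)methyl]pent-4-en-2-ol | `C=CC[C@@](CO[Si](c1ccccc1)(c1ccccc1)C(C)(C)C)(O)COCc1ccc(OC)cc1` | intermediate
7 | (4R)-4-[(tert-butyldiphenylsilyloxy)methyl]-5-(4-methoxybenzyloxy)-4-(triethylsilyloxy)pent-1-ene | `C=CC[C@@](CO[Si](c1ccccc1)(c1ccccc1)C(C)(C)C)(O[Si](CC)(CC)CC)COCc1ccc(OC)cc1` | intermediate
8 | ozonide of 7 (1,2,4-trioxolane carrying the C9 chain at C3) | `C1(C[C@@](CO[Si](c2ccccc2)(c2ccccc2)C(C)(C)C)(O[Si](CC)(CC)CC)COCc2ccc(OC)cc2)OCOO1` | intermediate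
9 | (3R)-3-[(tert-butyldiphenylsilyloxy)methyl]-4-(4-methoxybenzyloxy)-3-(triethylsilyloxy)butanal | `O=CC[C@@](CO[Si](c1ccccc1)(c1ccccc1)C(C)(C)C)(O[Si](CC)(CC)CC)COCc1ccc(OC)cc1` | intermediate
10 | methyl propiolate | `C#CC(=O)OC` | starting material
11 | methyl (4S,6R)-4-hydroxy-6-[(TBDPS-oxy)methyl]-7-(PMB-oxy)-6-(TES-oxy)hept-2-ynoate | `O[C@@H](C[C@@](CO[Si](c1ccccc1)(c1ccccc1)C(C)(C)C)(O[Si](CC)(CC)CC)COCc1ccc(OC)cc1)C#CC(=O)OC` | intermediate
12 | methyl (4S,6R)-4-(methacryloyloxy)-6-[(TBDPS-oxy)methyl]-7-(PMB-oxy)-6-(TES-oxy)hept-2-ynoate | `C=C(C)C(=O)O[C@@H](C[C@@](CO[Si](c1ccccc1)(c1ccccc1)C(C)(C)C)(O[Si](CC)(CC)CC)COCc1ccc(OC)cc1)C#CC(=O)OC` | intermediate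
13 | methyl (2Z,4S,6R)-2-(hydroxymethyl)-3-iodo-4-(methacryloyloxy)-6-[(TBDPS-oxy)methyl]-7-(PMB-oxy)-6-(TES-oxy)hept-2-enoate | `C=C(C)C(=O)O[C@@H](C[C@@](CO[Si](c1ccccc1)(c1ccccc1)C(C)(C)C)(O[Si](CC)(CC)CC)COCc1ccc(OC)cc1)/C(I)=C(\CO)C(=O)OC` | intermediate
14 | methyl (2Z,4S,6R)-2-(acetoxymethyl)-3-iodo-4-(methacryloyloxy)-6-[(TBDPS-oxy)methyl]-7-(PMB-oxy)-6-(TES-oxy)hept-2-enoate | `C=C(C)C(=O)O[C@@H](C[C@@](CO[Si](c1ccccc1)(c1ccccc1)C(C)(C)C)(O[Si](CC)(CC)CC)COCc1ccc(OC)cc1)/C(I)=C(\COC(C)=O)C(=O)OC` | intermediate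
15 | (Z)-3-methylpent-2-en-4-yn-1-ol | `C#C/C(C)=C\CO` | starting material
16 | [(2S,3R)-3-ethynyl-3-methyloxiran-2-yl]methanol | `OC[C@@H]1O[C@]1(C)C#C` | intermediate
17 | (2R,3R)-3-ethynyl-3-methyloxirane-2-carbaldehyde | `O=C[C@@H]1O[C@]1(C)C#C` | intermediate
18 | open-chain hydroxy ester: methyl (4R,5S,6S,8S,10R)-13-acetoxy-4,5-epoxy-6-hydroxy-8-(methacryloyloxy)-1-(PMB-oxy)-14-(TBDPS-oxy)-10-(TES-oxy)-1,2-secogermacr-7(11)-en-2-yn-12-oate, ester cis to C6 | `C=C(C)C(=O)O[C@@H](C[C@@](CO[Si](c1ccccc1)(c1ccccc1)C(C)(C)C)(O[Si](CC)(CC)CC)COCc1ccc(OC)cc1)/C([C@H](O)[C@@H]1O[C@]1(C)C#C)=C(\COC(C)=O)C(=O)OC` | intermediate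
19 | (4R,5S,6S,8S,10R)-13-acetoxy-4,5-epoxy-8-(methacryloyloxy)-1-(PMB-oxy)-14-(TBDPS-oxy)-10-(TES-oxy)-1,2-secogermacr-7(11)-en-2-yn-12,6-olide | `C=C(C)C(=O)O[C@@H](C[C@@](CO[Si](c1ccccc1)(c1ccccc1)C(C)(C)C)(O[Si](CC)(CC)CC)COCc1ccc(OC)cc1)C1=C(COC(C)=O)C(=O)O[C@@H]1[C@@H]1O[C@]1(C)C#C` | intermediate
20 | (4R,5S,6S,8S,10R)-13-acetoxy-4,5-epoxy-1-hydroxy-8-(methacryloyloxy)-14-(TBDPS-oxy)-10-(TES-oxy)-1,2-secogermacr-7(11)-en-2-yn-12,6-olide | `C=C(C)C(=O)O[C@@H](C[C@@](CO[Si](c1ccccc1)(c1ccccc1)C(C)(C)C)(O[Si](CC)(CC)CC)CO)C1=C(COC(C)=O)C(=O)O[C@@H]1[C@@H]1O[C@]1(C)C#C` | intermediate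
21 | (4R,5S,6S,8S,10R)-13-acetoxy-4,5-epoxy-1-hydroxy-2-iodo-8-(methacryloyloxy)-14-(TBDPS-oxy)-10-(TES-oxy)-1,2-secogermacr-7(11)-en-2-yn-12,6-olide | `C=C(C)C(=O)O[C@@H](C[C@@](CO[Si](c1ccccc1)(c1ccccc1)C(C)(C)C)(O[Si](CC)(CC)CC)CO)C1=C(COC(C)=O)C(=O)O[C@@H]1[C@@H]1O[C@]1(C)C#CI` | intermediate
22 | (4R,5S,6S,8S,10S)-13-acetoxy-4,5-epoxy-2-iodo-8-(methacryloyloxy)-1-oxo-14-(TBDPS-oxy)-10-(TES-oxy)-1,2-secogermacr-7(11)-en-2-yn-12,6-olide | `C=C(C)C(=O)O[C@@H](C[C@@](CO[Si](c1ccccc1)(c1ccccc1)C(C)(C)C)(O[Si](CC)(CC)CC)C=O)C1=C(COC(C)=O)C(=O)O[C@@H]1[C@@H]1O[C@]1(C)C#CI` | intermediate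
23 | (4R,5S,6S,8S,10S)-13-acetoxy-4,5-epoxy-10-hydroxy-2-iodo-8-(methacryloyloxy)-1-oxo-14-(TBDPS-oxy)-1,2-secogermacr-7(11)-en-2-yn-12,6-olide (cyclisation substrate) | `C=C(C)C(=O)O[C@@H](C[C@@](CO[Si](c1ccccc1)(c1ccccc1)C(C)(C)C)(O)C=O)C1=C(COC(C)=O)C(=O)O[C@@H]1[C@@H]1O[C@]1(C)C#CI` | intermediate
24 | (1S,4R,5S,6S,8S,10S)-13-acetoxy-4,5-epoxy-1,10-dihydroxy-8-(methacryloyloxy)-14-(TBDPS-oxy)germacr-7(11)-en-2-yn-12,6-olide (cyclodecyne diol) | `C=C(C)C(=O)O[C@H]1C[C@@](CO[Si](c3ccccc3)(c3ccccc3)C(C)(C)C)(O)[C@@H](O)C#C[C@@]2(C)O[C@H]2[C@H]2OC(=O)C(COC(C)=O)=C12` | intermediate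
25 | (1S,2Z,4R,5S,6S,8S,10S)-13-acetoxy-4,5-epoxy-1,10-dihydroxy-8-(methacryloyloxy)-14-(TBDPS-oxy)germacra-2,7(11)-dien-12,6-olide | `C=C(C)C(=O)O[C@H]1C[C@@](CO[Si](c3ccccc3)(c3ccccc3)C(C)(C)C)(O)[C@@H](O)/C=C\[C@@]2(C)O[C@H]2[C@H]2OC(=O)C(COC(C)=O)=C12` | intermediate
26 | (1R,2Z,4R,5S,6S,8S,10S)-13-acetoxy-1,10:4,5-diepoxy-8-(methacryloyloxy)-14-(TBDPS-oxy)germacra-2,7(11)-dien-12,6-olide | `C=C(C)C(=O)O[C@H]1C[C@@]2(CO[Si](c3ccccc3)(c3ccccc3)C(C)(C)C)O[C@@H]2/C=C\[C@@]2(C)O[C@H]2[C@H]2OC(=O)C(COC(C)=O)=C12` | intermediate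
27 | CNP0207684.1: (1R,2Z,4R,5S,6S,8S,10S)-13-acetoxy-1,10:4,5-diepoxy-14-hydroxy-8-(methacryloyloxy)germacra-2,7(11)-dien-12,6-olide | `C=C(C)C(=O)O[C@H]1C[C@@]2(CO)O[C@@H]2/C=C\[C@@]2(C)O[C@H]2[C@H]2OC(=O)C(COC(C)=O)=C12` | target

Total step count: 20. Longest linear sequence: 18 steps (steps 1–9 and 12–20).

Steps most likely to fail

Step 8. The risk is poor control of the C7=C11 geometry in the iodide-triggered aldol, so that the ester ends up cis to C8 instead of cis to iodine. The fallback makes the geometry irrelevant. Setting out from 12, the aldol isomer, the (2E)-hydroxymethyl iodoenoate F1, is acetylated (Ac2O, pyridine) to its acetate F2 and coupled with 17 under the conditions of step 12. The adduct, the open hydroxy ester F3, cannot lactonise because its ester is trans to the C6 hydroxyl. It is therefore irradiated (300 nm, acetone as solvent and sensitiser), so that E/Z photoisomerisation of the enoate feeds the lactonisable isomer 18, which closes to 19, where the route is rejoined.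

Step 17. The risk is poor facial selectivity at C1 during ring closure, because the conformational preference of the forming ten-membered ring may override the chromium chelate. The fallback sets C1 after the ring is closed. Setting out from 23, the cyclisation product, 24 together with its C1 epimer F4, is oxidised at the propargylic carbinol with MnO2 (CH2Cl2) to the cyclodecynone F5. The ynone is then reduced under catalyst control by transfer hydrogenation (RuCl[(R,R)-TsDPEN](p-cymene), i-PrOH) to 24, where the route is rejoined.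

Step 19. The risk is ionisation of the allylic oxyphosphonium intermediate (allylic transposition, elimination or loss of configuration at C1) instead of direct displacement. The fallback closes the epoxide before the alkyne is reduced, while C1 is propargylic and cannot transpose within the ring. Setting out from 24, the same cyclodehydration (PPh3, DIAD, toluene) gives the cyclodecyne bis-epoxide F6, and semihydrogenation as in step 18 then gives 26, where the route is rejoined.

Further compounds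
F1 | step 8 | methyl (2E,4S,6R)-2-(hydroxymethyl)-3-iodo-4-(methacryloyloxy)-6-[(TBDPS-oxy)methyl]-7-(PMB-oxy)-6-(TES-oxy)hept-2-enoate | `C=C(C)C(=O)O[C@@H](C[C@@](CO[Si](c1ccccc1)(c1ccccc1)C(C)(C)C)(O[Si](CC)(CC)CC)COCc1ccc(OC)cc1)/C(I)=C(/CO)C(=O)OC`
F2 | step 8 | methyl (2E,4S,6R)-2-(acetoxymethyl)-3-iodo-4-(methacryloyloxy)-6-[(TBDPS-oxy)methyl]-7-(PMB-oxy)-6-(TES-oxy)hept-2-enoate | `C=C(C)C(=O)O[C@@H](C[C@@](CO[Si](c1ccccc1)(c1ccccc1)C(C)(C)C)(O[Si](CC)(CC)CC)COCc1ccc(OC)cc1)/C(I)=C(/COC(C)=O)C(=O)OC`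
F3 | step 8 | C7=C11 geometric isomer of 18 (ester trans to the C6 hydroxyl) | `C=C(C)C(=O)O[C@@H](C[C@@](CO[Si](c1ccccc1)(c1ccccc1)C(C)(C)C)(O[Si](CC)(CC)CC)COCc1ccc(OC)cc1)/C([C@H](O)[C@@H]1O[C@]1(C)C#C)=C(/COC(C)=O)C(=O)OC`
F4 | step 17 | C1 epimer of 24 (1R,4R,5S,6S,8S,10S) | `C=C(C)C(=O)O[C@H]1C[C@@](CO[Si](c3ccccc3)(c3ccccc3)C(C)(C)C)(O)[C@H](O)C#C[C@@]2(C)O[C@H]2[C@H]2OC(=O)C(COC(C)=O)=C12`
F5 | step 17 | (4R,5S,6S,8S,10S)-13-acetoxy-4,5-epoxy-10-hydroxy-8-(methacryloyloxy)-1-oxo-14-(TBDPS-oxy)germacr-7(11)-en-2-yn-12,6-olide | `C=C(C)C(=O)O[C@H]1C[C@@](CO[Si](c3ccccc3)(c3ccccc3)C(C)(C)C)(O)C(=O)C#C[C@@]2(C)O[C@H]2[C@H]2OC(=O)C(COC(C)=O)=C12`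
F6 | step 19 | (1R,4R,5S,6S,8S,10S)-13-acetoxy-1,10:4,5-diepoxy-8-(methacryloyloxy)-14-(TBDPS-oxy)germacr-7(11)-en-2-yn-12,6-olide | `C=C(C)C(=O)O[C@H]1C[C@@]2(CO[Si](c3ccccc3)(c3ccccc3)C(C)(C)C)O[C@@H]2C#C[C@@]2(C)O[C@H]2[C@H]2OC(=O)C(COC(C)=O)=C12`
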